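**Plan**

- Retrosynthesis: the two silyl ethers are removed first, then the one strategic cut is made at the C6–C7 bond of the heptanoate chain (carbinol carbon to the CH2 on chromone C2), and last the 7-O-methyl ether.
- Enabling feature: the C2 methyl group of the 4H-chromen-4-one (γ-pyranone) ring is vinylogous to the C4 carbonyl through C2=C3. O4-silylation and loss of a methyl proton give the exocyclic 2-methylidene-2H-chromene (a pyrylium anhydrobase), a γ-nucleophile that regains the aromatic pyranone ring when it forms a C–C bond.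
- Forward: noreugenin → eugenin (7-O-methylation) → 4,5-bis-silyl dienol ether → catalytic enantioselective vinylogous Mukaiyama aldol addition to methyl 6-oxohexanoate, which joins chain and heterocycle → global desilylation. No ring is made; the chromone bicycle is bought intact.
- Stereochemistry: the only stereocentre, C6 (R), is set in the aldol step by an (S)-BINOL–Ti catalyst (Si-face attack on the aldehyde) and is not touched afterwards.

Key step: step 3

Assumption: noreugenin (1) and methyl 6-oxohexanoate (6) are taken as catalogue compounds. The sense of induction in step 3 is assigned by analogy and would be confirmed on the product.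

**Step 1**
Reactants: 1 noreugenin (5,7-dihydroxy-2-methyl-4H-chromen-4-one)
Product: 2 eugenin (5-hydroxy-7-methoxy-2-methyl-4H-chromen-4-one)
Conditions: MeI (1.05 equiv), K2CO3 (1.1 equiv), acetone, reflux
Reagents that add atoms: iodomethane, CI
Why: Williamson ether synthesis; the 7-OH, para to the ring carbonyl and the more acidic phenol, is alkylated while the 5-OH stays locked in its hydrogen bond to the C4 carbonyl, so one equivalent of MeI should give the 7-monomethyl ether.

**Step 2**
Reactants: 2 eugenin
Product: 5 4,5-bis(tert-butyldimethylsilyloxy)-7-methoxy-2-methylidene-2H-chromene, via 5-O-TBS-eugenin 3 (not isolated), via 4-silyloxybenzopyrylium triflate 4 (not isolated)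
Conditions: TBSOTf (2.2 equiv), Et3N (3 equiv), CH2Cl2, 0 °C → rt; pentane, filtration under Ar, used crude
Reagents that add atoms: tert-butyldimethylsilyl trifluoromethanesulfonate (TBSOTf), CC(C)(C)[Si](C)(C)OS(=O)(=O)C(F)(F)F
Why: Silyl triflate/amine soft enolisation, in which the phenol is silylated, O-silylation of the pyranone carbonyl gives the 4-silyloxybenzopyrylium ion, and its 2-methyl group, acidic like that of a 2-methylpyrylium salt, is deprotonated by Et3N to the neutral anhydrobase (an extended silyl dienol ether).

**Step 3**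
Reactants: 5 4,5-bis(tert-butyldimethylsilyloxy)-7-methoxy-2-methylidene-2H-chromene; 6 methyl 6-oxohexanoate
Product: 8 methyl (6R)-6-[(tert-butyldimethylsilyl)oxy]-7-{5-[(tert-butyldimethylsilyl)oxy]-7-methoxy-4-oxo-4H-chromen-2-yl}heptanoate, via benzopyrylium aldolate 7 (not isolated)
Conditions: Ti(Oi-Pr)4 (20 mol%), (S)-BINOL (20 mol%), 4 Å MS, THF, rt; then 6, then 5 (1.3 equiv), −78 → −20 °C; aq. NaHCO3
Reagents that add atoms: none
Why: Proposed new method: the (S)-BINOL–Ti(IV) complex activates the aldehyde of 6, and the exocyclic methylidene carbon of 5 (the anhydrobase of a 2-methyl-4-silyloxybenzopyrylium ion) attacks it through an open transition state to give the aromatic benzopyrylium aldolate 7, whose O4 silyl group then passes to the titanium-bound alkoxide and releases 8 and the catalyst. The closest known reaction type is the Ti–BINOL-catalysed vinylogous Mukaiyama aldol addition of the isosteric 6-methylidene-4-silyloxy-1,3-dioxins (dioxinone dienolates) to aliphatic aldehydes, and the same C–C bond is known to form, without enantiocontrol, from lithiated 2-methylchromones and aldehydes. No ring is closed. The C6 stereocentre is set by the catalyst alone: by analogy with BINOL–Ti aldehyde additions the (S)-ligand should expose the Si face of the aldehyde, which corresponds to the (R) carbinol here, and the assignment would be confirmed by Mosher ester analysis. The step needs attack through the exocyclic carbon and not through C3, which is secured because only the former regains the aromatic pyrylium ring (and the ring-locked s-trans diene cannot undergo a hetero-Diels–Alder reaction), and it needs the aldehyde to react in preference to the methyl ester, which the far higher electrophilicity of the titanium-bound aldehyde secures. The peri 5-silyloxy group masks the phenol and screens the Lewis-basic C4 carbonyl of the product from titanium, so that turnover should not be blocked.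

**Step 4**
Reactants: 8 methyl (6R)-6-[(tert-butyldimethylsilyl)oxy]-7-{5-[(tert-butyldimethylsilyl)oxy]-7-methoxy-4-oxo-4H-chromen-2-yl}heptanoate (crude material that has already lost the 5-O-silyl group is carried along)
Product: 10 Penithochromone O, methyl (6R)-6-hydroxy-7-(5-hydroxy-7-methoxy-4-oxo-4H-chromen-2-yl)heptanoate, via 5-hydroxy 6-O-TBS ether 9 (not isolated)
Conditions: HF·pyridine, pyridine, THF, 0 °C → rt
Reagents that add atoms: none
Why: Fluoride-mediated silyl ether cleavage under weakly acidic conditions, which should spare the methyl ester and avoid base-induced β-elimination of the C6 oxygen; the strained peri aryl silyl ether, activated by the neighbouring carbonyl, should fall first, and the stereocentre is not involved.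

**Compound list**

1 | noreugenin, 5,7-dihydroxy-2-methyl-4H-chromen-4-one | Cc1cc(=O)c2c(O)cc(O)cc2o1 | starting material
2 | eugenin, 5-hydroxy-7-methoxy-2-methyl-4H-chromen-4-one | Cc1cc(=O)c2c(O)cc(OC)cc2o1 | intermediate
3 | 5-[(tert-butyldimethylsilyl)oxy]-7-methoxy-2-methyl-4H-chromen-4-one (not isolated) | Cc1cc(=O)c2c(O[Si](C)(C)C(C)(C)C)cc(OC)cc2o1 | intermediate
4 | 4,5-bis[(tert-butyldimethylsilyl)oxy]-7-methoxy-2-methylchromenylium trifluoromethanesulfonate (not isolated) | Cc1cc(O[Si](C)(C)C(C)(C)C)c2c(O[Si](C)(C)C(C)(C)C)cc(OC)cc2[o+]1.[O-]S(=O)(=O)C(F)(F)F | intermediate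
5 | 4,5-bis(tert-butyldimethylsilyloxy)-7-methoxy-2-methylidene-2H-chromene | C=C1C=C(O[Si](C)(C)C(C)(C)C)c2c(O[Si](C)(C)C(C)(C)C)cc(OC)cc2O1 | intermediate
6 | methyl 6-oxohexanoate | COC(=O)CCCCC=O | starting material
7 | (R)-configured 4,5-bis(silyloxy)benzopyrylium aldolate, drawn as the zwitterion without titanium (not isolated) | COC(=O)CCCC[C@@H]([O-])Cc1cc(O[Si](C)(C)C(C)(C)C)c2c(O[Si](C)(C)C(C)(C)C)cc(OC)cc2[o+]1 | intermediate
8 | methyl (6R)-6-[(tert-butyldimethylsilyl)oxy]-7-{5-[(tert-butyldimethylsilyl)oxy]-7-methoxy-4-oxo-4H-chromen-2-yl}heptanoate | COC(=O)CCCC[C@@H](O[Si](C)(C)C(C)(C)C)Cc1cc(=O)c2c(O[Si](C)(C)C(C)(C)C)cc(OC)cc2o1 | intermediate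
9 | methyl (6R)-6-[(tert-butyldimethylsilyl)oxy]-7-(5-hydroxy-7-methoxy-4-oxo-4H-chromen-2-yl)heptanoate (not isolated) | COC(=O)CCCC[C@@H](O[Si](C)(C)C(C)(C)C)Cc1cc(=O)c2c(O)cc(OC)cc2o1 | intermediate
10 | Penithochromone O, methyl (6R)-6-hydroxy-7-(5-hydroxy-7-methoxy-4-oxo-4H-chromen-2-yl)heptanoate | COC(=O)CCCC[C@@H](O)Cc1cc(=O)c2c(O)cc(OC)cc2o1 | target

**Count**

Total steps: 4. Longest linear sequence: 4 steps (1 → 2 → 5 → 8 → 10); 6 enters at step 3.

**Steps most likely to fail**

Step 3 (Proposed new method). What may go wrong: weak enantiofacial discrimination with this untested nucleophile, or stalled turnover if the Lewis-basic pyranone product or a phenoxide freed by loss of the 5-O-silyl group ties up titanium. Fallback, known chemistry throughout, from 2 back to 10: eugenin 2 is protected (MOMCl, i-Pr2NEt) as 7-methoxy-5-(methoxymethoxy)-2-methyl-4H-chromen-4-one F1. Its lithium dienolate (LDA, THF, −78 °C) is added to 6, the standard aldol reaction of 2-methylchromones, to give racemic methyl 6-hydroxy-7-[7-methoxy-5-(methoxymethoxy)-4-oxo-4H-chromen-2-yl]heptanoate F2. Dess–Martin oxidation gives methyl 7-[7-methoxy-5-(methoxymethoxy)-4-oxo-4H-chromen-2-yl]-6-oxoheptanoate F3. Reduction with an (R)-selective ketoreductase (NADPH recycled with i-PrOH, buffer) should give methyl (6R)-6-hydroxy-7-[7-methoxy-5-(methoxymethoxy)-4-oxo-4H-chromen-2-yl]heptanoate F4. Methanolic HCl then removes the MOM group and gives 10.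

Step 2. What may go wrong: incomplete silylation of the hydrogen-bonded 5-OH, C-silylation of the methylidene carbon by excess silyl triflate, or hydrolysis of the crowded peri-bis(silyloxy) dienol ether during isolation. Fallback from 2 back to 9, with the phenol masked as a methyl ether and the dienol ether made through the lithium dienolate: 2 is methylated further (MeI, K2CO3, DMF, 60 °C) to 5,7-dimethoxy-2-methyl-4H-chromen-4-one F5. Its lithium dienolate (LDA, THF, −78 °C) is O-silylated with TBSCl to tert-butyl[(5,7-dimethoxy-2-methylidene-2H-chromen-4-yl)oxy]dimethylsilane F6. This takes the place of 5 under the conditions of step 3 with 6 and should give methyl (6R)-6-[(tert-butyldimethylsilyl)oxy]-7-(5,7-dimethoxy-4-oxo-4H-chromen-2-yl)heptanoate F7. BCl3 (CH2Cl2, −78 °C) then removes only the peri 5-O-methyl group, through its boron chelate with the C4 carbonyl, to give 9, which is desilylated as in step 4.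

Step 4. What may go wrong: slow cleavage of the secondary silyl ether and, on forcing, acid-promoted dehydration of the β-hydroxy chromone to the conjugated 2-alkenylchromone. Fallback from 2 back to 10, with a protecting group that needs no fluoride: TESOTf/Et3N converts 2 into 4,5-bis(triethylsilyloxy)-7-methoxy-2-methylidene-2H-chromene F8. Addition to 6 under the conditions of step 3 should give methyl (6R)-6-(triethylsilyloxy)-7-[5-(triethylsilyloxy)-7-methoxy-4-oxo-4H-chromen-2-yl]heptanoate F9. Both triethylsilyl ethers are then cleaved by PPTS in MeOH at rt to give 10.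

**Further compounds**

F1 | step 3 | 7-methoxy-5-(methoxymethoxy)-2-methyl-4H-chromen-4-one | Cc1cc(=O)c2c(OCOC)cc(OC)cc2o1
F2 | step 3 | methyl 6-hydroxy-7-[7-methoxy-5-(methoxymethoxy)-4-oxo-4H-chromen-2-yl]heptanoate (racemic) | COC(=O)CCCCC(O)Cc1cc(=O)c2c(OCOC)cc(OC)cc2o1
F3 | step 3 | methyl 7-[7-methoxy-5-(methoxymethoxy)-4-oxo-4H-chromen-2-yl]-6-oxoheptanoate | COC(=O)CCCCC(=O)Cc1cc(=O)c2c(OCOC)cc(OC)cc2o1
F4 | step 3 | methyl (6R)-6-hydroxy-7-[7-methoxy-5-(methoxymethoxy)-4-oxo-4H-chromen-2-yl]heptanoate | COC(=O)CCCC[C@@H](O)Cc1cc(=O)c2c(OCOC)cc(OC)cc2o1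
F5 | step 2 | 5,7-dimethoxy-2-methyl-4H-chromen-4-one | Cc1cc(=O)c2c(OC)cc(OC)cc2o1
F6 | step 2 | tert-butyl[(5,7-dimethoxy-2-methylidene-2H-chromen-4-yl)oxy]dimethylsilane | C=C1C=C(O[Si](C)(C)C(C)(C)C)c2c(OC)cc(OC)cc2O1
F7 | step 2 | methyl (6R)-6-[(tert-butyldimethylsilyl)oxy]-7-(5,7-dimethoxy-4-oxo-4H-chromen-2-yl)heptanoate | COC(=O)CCCC[C@@H](O[Si](C)(C)C(C)(C)C)Cc1cc(=O)c2c(OC)cc(OC)cc2o1
F8 | step 4 | 4,5-bis(triethylsilyloxy)-7-methoxy-2-methylidene-2H-chromene | C=C1C=C(O[Si](CC)(CC)CC)c2c(O[Si](CC)(CC)CC)cc(OC)cc2O1
F9 | step 4 | methyl (6R)-6-(triethylsilyloxy)-7-[5-(triethylsilyloxy)-7-methoxy-4-oxo-4H-chromen-2-yl]heptanoate | COC(=O)CCCC[C@@H](O[Si](CC)(CC)CC)Cc1cc(=O)c2c(O[Si](CC)(CC)CC)cc(OC)cc2o1
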